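**Strategy**

The isoflavone is cut through ring C at O1–C8a, C4–C4a and O1–C2. The feature exploited is that O1 and the C4 carbonyl sit on adjacent ring A carbons (C8a and C4a), with the C5 oxygen flanking C4a. A benzyloxy-polarised aryne, released from an ortho-silylaryl triflate, inserts into the acyl C–O bond of an (E)-2-aryl-3-methoxyacrylic acid; the phenoxide so formed displaces methoxide at C2. One operation thus joins ring A to the ring B fragment and closes ring C. The C8 hydroxyl follows by bromination and borylation–oxidation at the only free ring A carbon, and hydrogenolysis of three benzyl ethers ends the route.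

Key step: step 12

Remark: ketene dithioacetal S-oxide 14 should form as a mixture of alkene isomers, racemic at sulfur; both features vanish in step 9, so its SMILES carries no stereodescriptor. Sodium enolate 17 is configurationally labile and is drawn in the geometry carried into 18.

**Route**

Step 1
Reactants: 1 methyl 3,5-dihydroxy-4-methoxybenzoate
Product: 2 methyl 3,5-bis(benzyloxy)-4-methoxybenzoate
Conditions: BnBr (2.4 equiv), K2CO3, DMF, 60 °C
Reagents that add atoms: benzyl bromide, BrCc1ccccc1
Why: Williamson O-alkylation of both phenols by SN2 displacement of bromide, under which the methyl ester and the 4-methoxy group are untouched.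

Step 2
Reactants: 2 methyl 3,5-bis(benzyloxy)-4-methoxybenzoate
Product: 3 [3,5-bis(benzyloxy)-4-methoxyphenyl]methanol
Conditions: LiAlH4, THF, 0 °C → rt
Reagents that add atoms: none
Why: Hydride reduction of the benzoate ester to the benzylic alcohol by LiAlH4, which leaves aryl benzyl and methyl ethers intact.

Step 3
Reactants: 3 [3,5-bis(benzyloxy)-4-methoxyphenyl]methanol
Product: 4 3,5-bis(benzyloxy)-4-methoxybenzaldehyde
Conditions: MnO2 (activated, excess), CH2Cl2, rt
Reagents that add atoms: none
Why: Chemoselective heterogeneous oxidation of a benzylic alcohol by MnO2, which stops at the aldehyde.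

Step 4
Reactants: 4 3,5-bis(benzyloxy)-4-methoxybenzaldehyde
Product: 6 3,5-bis(benzyloxy)-4-methoxyphenol, via aryl formate 5 (not isolated)
Conditions: mCPBA, CH2Cl2, rt; then K2CO3 (cat.), MeOH, rt
Reagents that add atoms: 3-chloroperoxybenzoic acid (mCPBA), OOC(=O)c1cccc(Cl)c1
Why: Baeyer–Villiger (Dakin-type) oxidation, in which the electron-rich trialkoxyaryl group of the Criegee adduct migrates in preference to hydrogen to give formate 5, which mild methanolysis converts into the phenol.

Step 5
Reactants: 6 3,5-bis(benzyloxy)-4-methoxyphenol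
Product: 7 3,5-bis(benzyloxy)-2-bromo-4-methoxyphenol
Conditions: NBS (1.0 equiv), CH2Cl2, −20 → 0 °C
Reagents that add atoms: N-bromosuccinimide, O=C1CCC(=O)N1Br
Why: Electrophilic aromatic bromination ortho to the free phenol; the two ortho carbons are equivalent by symmetry and the para carbon is blocked, so one equivalent of NBS at low temperature should give a single monobromide.

Step 6
Reactants: 7 3,5-bis(benzyloxy)-2-bromo-4-methoxyphenol
Product: 10 3,5-bis(benzyloxy)-4-methoxy-2-(trimethylsilyl)phenyl trifluoromethanesulfonate, via aryl silyl ether 8 (not isolated), via lithium silylphenoxide 9 (not isolated)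
Conditions: HMDS, THF, 65 °C, then evaporation; n-BuLi, THF, −78 °C; Tf2O, −78 °C → rt
Reagents that add atoms: hexamethyldisilazane, C[Si](C)(C)N[Si](C)(C)C; trifluoromethanesulfonic anhydride, O=S(=O)(OS(=O)(=O)C(F)(F)F)C(F)(F)F
Why: O-silylation, bromine–lithium exchange and anionic 1,3 O-to-C silyl migration (retro-Brook rearrangement) place the trimethylsilyl group on the former C–Br carbon, and the lithium phenoxide is trapped by Tf2O; exchange at −78 °C is far faster than any attack of n-BuLi on the benzyl ethers.

Step 7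
Reactants: 11 3-hydroxy-4,5-dimethoxybenzaldehyde
Product: 12 3-(benzyloxy)-4,5-dimethoxybenzaldehyde
Conditions: BnBr, K2CO3, DMF, 60 °C
Reagents that add atoms: benzyl bromide, BrCc1ccccc1
Why: Williamson O-alkylation of the single phenol, with the aldehyde inert to carbonate.

Step 8
Reactants: 12 3-(benzyloxy)-4,5-dimethoxybenzaldehyde; 13 methyl (methylsulfinyl)methyl sulfide
Product: 14 1-(benzyloxy)-2,3-dimethoxy-5-[2-(methylsulfinyl)-2-(methylsulfanyl)ethenyl]benzene
Conditions: Triton B (cat., 40% in MeOH), THF, reflux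
Reagents that add atoms: none
Why: Knoevenagel-type condensation of the sulfur-stabilised carbanion of 13 with the non-enolisable aldehyde under hydroxide catalysis (first stage of the Ogura–Tsuchihashi arylacetate synthesis).

Step 9
Reactants: 14 1-(benzyloxy)-2,3-dimethoxy-5-[2-(methylsulfinyl)-2-(methylsulfanyl)ethenyl]benzene
Product: 15 methyl [3-(benzyloxy)-4,5-dimethoxyphenyl]acetate
Conditions: HCl (2 M in MeOH), rt → 40 °C
Reagents that add atoms: methanol, CO
Why: Acid-catalysed methanolysis of the ketene dithioacetal S-oxide (second stage of the Ogura–Tsuchihashi synthesis): C-protonation gives a sulfur-stabilised cation that takes up methanol and collapses to the arylacetic ester with loss of dimethyl disulfide, conditions that aryl benzyl ethers tolerate.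

Step 10
Reactants: 15 methyl [3-(benzyloxy)-4,5-dimethoxyphenyl]acetate; 16 methyl formate
Product: 18 methyl (E)-2-[3-(benzyloxy)-4,5-dimethoxyphenyl]-3-methoxyacrylate, via sodium enolate 17 (not isolated)
Conditions: NaH, HCO2Me, DMF, 0 °C → rt; then Me2SO4, 0 °C → rt
Reagents that add atoms: dimethyl sulfate, COS(=O)(=O)OC
Why: Crossed Claisen formylation of the arylacetate, driven by formation of the stabilised enolate 17, then O-methylation of that enolate by the hard electrophile Me2SO4 in DMF, which should give mainly the thermodynamically preferred (E)-β-methoxyacrylate (methoxy trans to the ester).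

Step 11
Reactants: 18 methyl (E)-2-[3-(benzyloxy)-4,5-dimethoxyphenyl]-3-methoxyacrylate
Product: 19 (E)-2-[3-(benzyloxy)-4,5-dimethoxyphenyl]-3-methoxyacrylic acid
Conditions: LiOH·H2O, THF/MeOH/H2O, 40 °C; then 1 M HCl, 0 °C, pH 3
Reagents that add atoms: lithium hydroxide, [Li+].[OH-]
Why: Saponification of the methyl ester by acyl–oxygen cleavage; the vinylogous carbonate unit should survive aqueous LiOH and brief cold acidification, as it does in the preparation of simpler 3-methoxyacrylic acids.

Step 12
Reactants: 10 3,5-bis(benzyloxy)-4-methoxy-2-(trimethylsilyl)phenyl trifluoromethanesulfonate (1.5 equiv); 19 (E)-2-[3-(benzyloxy)-4,5-dimethoxyphenyl]-3-methoxyacrylic acid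
Product: 22 5,7-bis(benzyloxy)-3-[3-(benzyloxy)-4,5-dimethoxyphenyl]-6-methoxy-4H-chromen-4-one, via aryne 20 (not isolated), via hydroxyaryl ketone 21 (not isolated)
Conditions: CsF (4 equiv), THF, 125 °C, sealed tube
Reagents that add atoms: none
Why: Fluoride removes the silyl group and triflate departs to give aryne 20; the carboxylate of 19 adds to the aryne carbon remote from the flanking benzyloxy group (future C8a), the aryl anion left beside that benzyloxy group (future C4a) attacks the neighbouring ester carbonyl through a four-membered alkoxide that opens to the ortho-acyl phenoxide of 21, and this phenoxide adds to the β-methoxy enone and expels methoxide. The reaction type is the established fluoride-mediated insertion of arynes into the acyl C–O bond of carboxylic acids, which with unsaturated acids is known to continue by conjugate closure to chromanones, flavones and xanthones; loss of methoxide after the conjugate addition is the only added event and mirrors the classical closure of 2-hydroxyaryl β-alkoxyvinyl ketones to chromones. Ring C closes by a 6-endo-trig oxa-Michael addition followed by E1cB loss of methoxide (overall addition–elimination at C2), so the alkene geometry of 19 is of no consequence and no stereocenter is created. The one selectivity required is the regiochemistry of carboxylate addition, and it is secured by the single inductively withdrawing benzyloxy group beside the triple bond, which distorts the aryne so that nucleophiles enter at the distal carbon, while the other flank carries only hydrogen. Acyl transfer must outrun protonation of the aryl anion, which hot THF with sparingly soluble CsF favours, and the acid proton finally neutralises the expelled methoxide as methanol.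

Step 13
Reactants: 22 5,7-bis(benzyloxy)-3-[3-(benzyloxy)-4,5-dimethoxyphenyl]-6-methoxy-4H-chromen-4-one
Product: 23 5,7-bis(benzyloxy)-3-[3-(benzyloxy)-4,5-dimethoxyphenyl]-8-bromo-6-methoxy-4H-chromen-4-one
Conditions: NBS (1.05 equiv), DMF, 0 °C → rt, dark
Reagents that add atoms: N-bromosuccinimide, O=C1CCC(=O)N1Br
Why: Electrophilic aromatic bromination at C8, the only unsubstituted ring A carbon, which is activated by three oxygen donors (O1 and the C7 benzyloxy group ortho, the C5 benzyloxy group para), one more than any ring B position, while C2 of the pyranone is electron-poor.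

Step 14
Reactants: 23 5,7-bis(benzyloxy)-3-[3-(benzyloxy)-4,5-dimethoxyphenyl]-8-bromo-6-methoxy-4H-chromen-4-one
Product: 25 5,7-bis(benzyloxy)-3-[3-(benzyloxy)-4,5-dimethoxyphenyl]-8-hydroxy-6-methoxy-4H-chromen-4-one, via pinacol boronate 24 (not isolated)
Conditions: Pd2(dba)3 (cat.), XPhos, B2pin2, KOAc, 1,4-dioxane, 100 °C; then THF, 30% aq H2O2, NaHCO3, 0 °C → rt
Reagents that add atoms: hydrogen peroxide, OO; bis(pinacolato)diboron, CC1(C)OB(OC1(C)C)B1OC(C)(C)C(C)(C)O1 (its boron is retained only in 24)
Why: Miyaura borylation with a bulky biarylphosphine palladium catalyst suited to doubly ortho-substituted bromides, then oxidative 1,2-migration of the aryl group from boron to oxygen with mildly basic H2O2; telescoping limits protodeboronation of the electron-rich boronate and the weak base spares the pyranone.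

Step 15
Reactants: 25 5,7-bis(benzyloxy)-3-[3-(benzyloxy)-4,5-dimethoxyphenyl]-8-hydroxy-6-methoxy-4H-chromen-4-one
Product: 26 5,7,8-trihydroxy-3-(3-hydroxy-4,5-dimethoxyphenyl)-6-methoxy-4H-chromen-4-one
Conditions: H2 (1 atm), 10% Pd/C, degassed THF/MeOH, rt; filtration under argon
Reagents that add atoms: none
Why: Catalytic hydrogenolysis of the three benzylic C–O bonds on Pd/C; the C2=C3 bond of the vinylogous ester is hydrogenated much more slowly, so stopping at the calculated uptake should leave ring C intact, and the reducing medium protects the air-sensitive trihydroxy ring A.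

**Compound list**

1 | methyl 3,5-dihydroxy-4-methoxybenzoate | COC(=O)c1cc(O)c(OC)c(O)c1 | starting material
2 | methyl 3,5-bis(benzyloxy)-4-methoxybenzoate | COC(=O)c1cc(OCc2ccccc2)c(OC)c(OCc2ccccc2)c1 | intermediate
3 | [3,5-bis(benzyloxy)-4-methoxyphenyl]methanol | OCc1cc(OCc2ccccc2)c(OC)c(OCc2ccccc2)c1 | intermediate
4 | 3,5-bis(benzyloxy)-4-methoxybenzaldehyde | O=Cc1cc(OCc2ccccc2)c(OC)c(OCc2ccccc2)c1 | intermediate
5 | 3,5-bis(benzyloxy)-4-methoxyphenyl formate | O=COc1cc(OCc2ccccc2)c(OC)c(OCc2ccccc2)c1 | intermediate (not isolated)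
6 | 3,5-bis(benzyloxy)-4-methoxyphenol | Oc1cc(OCc2ccccc2)c(OC)c(OCc2ccccc2)c1 | intermediate
7 | 3,5-bis(benzyloxy)-2-bromo-4-methoxyphenol | Oc1cc(OCc2ccccc2)c(OC)c(OCc2ccccc2)c1Br | intermediate
8 | [3,5-bis(benzyloxy)-2-bromo-4-methoxyphenoxy]trimethylsilane | C[Si](C)(C)Oc1cc(OCc2ccccc2)c(OC)c(OCc2ccccc2)c1Br | intermediate (not isolated)
9 | lithium 3,5-bis(benzyloxy)-4-methoxy-2-(trimethylsilyl)phenoxide | [Li+].[O-]c1cc(OCc2ccccc2)c(OC)c(OCc2ccccc2)c1[Si](C)(C)C | intermediate (not isolated)
10 | 3,5-bis(benzyloxy)-4-methoxy-2-(trimethylsilyl)phenyl trifluoromethanesulfonate | COc1c(OCc2ccccc2)cc(OS(=O)(=O)C(F)(F)F)c([Si](C)(C)C)c1OCc1ccccc1 | intermediate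
11 | 3-hydroxy-4,5-dimethoxybenzaldehyde | COc1cc(C=O)cc(O)c1OC | starting material
12 | 3-(benzyloxy)-4,5-dimethoxybenzaldehyde | COc1cc(C=O)cc(OCc2ccccc2)c1OC | intermediate
13 | methyl (methylsulfinyl)methyl sulfide | CSCS(C)=O | starting material
14 | 1-(benzyloxy)-2,3-dimethoxy-5-[2-(methylsulfinyl)-2-(methylsulfanyl)ethenyl]benzene (alkene isomer mixture, racemic at sulfur) | CSC(=Cc1cc(OC)c(OC)c(OCc2ccccc2)c1)S(C)=O | intermediate
15 | methyl [3-(benzyloxy)-4,5-dimethoxyphenyl]acetate | COC(=O)Cc1cc(OC)c(OC)c(OCc2ccccc2)c1 | intermediate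
16 | methyl formate | COC=O | starting material
17 | sodium (E)-2-[3-(benzyloxy)-4,5-dimethoxyphenyl]-3-methoxy-3-oxoprop-1-en-1-olate | [Na+].[O-]/C=C(/C(=O)OC)c1cc(OC)c(OC)c(OCc2ccccc2)c1 | intermediate (not isolated)
18 | methyl (E)-2-[3-(benzyloxy)-4,5-dimethoxyphenyl]-3-methoxyacrylate | CO/C=C(/C(=O)OC)c1cc(OC)c(OC)c(OCc2ccccc2)c1 | intermediate
19 | (E)-2-[3-(benzyloxy)-4,5-dimethoxyphenyl]-3-methoxyacrylic acid | CO/C=C(/C(=O)O)c1cc(OC)c(OC)c(OCc2ccccc2)c1 | intermediate
20 | 3,5-bis(benzyloxy)-4-methoxybenzyne (1,2-didehydrobenzene) | COC1=C(OCc2ccccc2)C#CC=C1OCc1ccccc1 | intermediate (not isolated)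
21 | (E)-1-[2,4-bis(benzyloxy)-6-hydroxy-3-methoxyphenyl]-2-[3-(benzyloxy)-4,5-dimethoxyphenyl]-3-methoxyprop-2-en-1-one | CO/C=C(/C(=O)c1c(O)cc(OCc2ccccc2)c(OC)c1OCc1ccccc1)c1cc(OC)c(OC)c(OCc2ccccc2)c1 | intermediate (not isolated)
22 | 5,7-bis(benzyloxy)-3-[3-(benzyloxy)-4,5-dimethoxyphenyl]-6-methoxy-4H-chromen-4-one | COc1cc(-c2coc3cc(OCc4ccccc4)c(OC)c(OCc4ccccc4)c3c2=O)cc(OCc2ccccc2)c1OC | intermediate
23 | 5,7-bis(benzyloxy)-3-[3-(benzyloxy)-4,5-dimethoxyphenyl]-8-bromo-6-methoxy-4H-chromen-4-one | COc1cc(-c2coc3c(Br)c(OCc4ccccc4)c(OC)c(OCc4ccccc4)c3c2=O)cc(OCc2ccccc2)c1OC | intermediate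
24 | 5,7-bis(benzyloxy)-3-[3-(benzyloxy)-4,5-dimethoxyphenyl]-6-methoxy-8-(4,4,5,5-tetramethyl-1,3,2-dioxaborolan-2-yl)-4H-chromen-4-one | COc1cc(-c2coc3c(B5OC(C)(C)C(C)(C)O5)c(OCc4ccccc4)c(OC)c(OCc4ccccc4)c3c2=O)cc(OCc2ccccc2)c1OC | intermediate (not isolated)
25 | 5,7-bis(benzyloxy)-3-[3-(benzyloxy)-4,5-dimethoxyphenyl]-8-hydroxy-6-methoxy-4H-chromen-4-one | COc1cc(-c2coc3c(O)c(OCc4ccccc4)c(OC)c(OCc4ccccc4)c3c2=O)cc(OCc2ccccc2)c1OC | intermediate
26 | 5,7,8-trihydroxy-3-(3-hydroxy-4,5-dimethoxyphenyl)-6-methoxy-4H-chromen-4-one | COc1cc(-c2coc3c(O)c(O)c(OC)c(O)c3c2=O)cc(O)c1OC | target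

**Count and risks**

Total step count: 15. Longest linear sequence: 10 steps (steps 1–6, then 12–15, from compound 1).

Step 12 is the most likely to fail. The aryl anion may be protonated before it reaches the weakly electrophilic vinylogous-carbonate carbonyl, so that O-arylation occurs without acyl transfer. The β-methoxyacrylate may also be degraded by fluoride or methoxide at 125 °C before insertion. The fallback separates ring A–C4 bond formation from the supply of C2; it sets out from ester 15 and aryne precursor 10 and returns at 22. Ester 15 would be saponified with LiOH to [3-(benzyloxy)-4,5-dimethoxyphenyl]acetic acid F1, whose ordinary carboxyl carbon belongs to the acid class for which the insertion is established. With 10 and CsF in THF at 125 °C, F1 should give the deoxybenzoin 1-[2,4-bis(benzyloxy)-6-hydroxy-3-methoxyphenyl]-2-[3-(benzyloxy)-4,5-dimethoxyphenyl]ethanone F2 with the same aryne regiochemistry. Heating F2 with N,N-dimethylformamide dimethyl acetal in toluene should give the enaminone (E)-1-[2,4-bis(benzyloxy)-6-hydroxy-3-methoxyphenyl]-2-[3-(benzyloxy)-4,5-dimethoxyphenyl]-3-(dimethylamino)prop-2-en-1-one F3, which closes with loss of dimethylamine to 22 (classical isoflavone closure).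

Step 13 is next. Site selectivity may be poor, with electrophilic attack on the electron-rich ring B at C2' or C6' competing with C8, or with over-bromination. The fallback uses a free phenol to direct the halogen; it sets out from 22 and returns at 23. Chelation-controlled cleavage of the peri C5 benzyl ether (BCl3, 1 equiv, CH2Cl2, −78 °C) should give 7-(benzyloxy)-3-[3-(benzyloxy)-4,5-dimethoxyphenyl]-5-hydroxy-6-methoxy-4H-chromen-4-one F4. Its phenol directs NBS to the para carbon C8, which should give 7-(benzyloxy)-3-[3-(benzyloxy)-4,5-dimethoxyphenyl]-8-bromo-5-hydroxy-6-methoxy-4H-chromen-4-one F5. Re-benzylation of F5 (BnBr, K2CO3, DMF, 60 °C) should give 23.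

Step 14 is third. Oxidative addition and boryl transfer may be slow at the doubly ortho-flanked C8–Br bond, with competing protodebromination, or the boronate may protodeboronate before oxidation. The fallback forms the C8–O bond directly by cross-coupling; it sets out from 23 and returns at target 26. Palladium-catalysed etherification of 23 with benzyl alcohol ([(allyl)PdCl]2, RockPhos, Cs2CO3, toluene, 90 °C) should give 5,7,8-tris(benzyloxy)-3-[3-(benzyloxy)-4,5-dimethoxyphenyl]-6-methoxy-4H-chromen-4-one F6. Hydrogenolysis of its four benzyl ethers under the conditions of step 15 should give 26.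

**Further compounds**

F1 | step 12 | [3-(benzyloxy)-4,5-dimethoxyphenyl]acetic acid | OC(=O)Cc1cc(OC)c(OC)c(OCc2ccccc2)c1
F2 | step 12 | 1-[2,4-bis(benzyloxy)-6-hydroxy-3-methoxyphenyl]-2-[3-(benzyloxy)-4,5-dimethoxyphenyl]ethanone | O=C(Cc1cc(OC)c(OC)c(OCc2ccccc2)c1)c1c(O)cc(OCc2ccccc2)c(OC)c1OCc1ccccc1
F3 | step 12 | (E)-1-[2,4-bis(benzyloxy)-6-hydroxy-3-methoxyphenyl]-2-[3-(benzyloxy)-4,5-dimethoxyphenyl]-3-(dimethylamino)prop-2-en-1-one | CN(C)/C=C(/C(=O)c1c(O)cc(OCc2ccccc2)c(OC)c1OCc1ccccc1)c1cc(OC)c(OC)c(OCc2ccccc2)c1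
F4 | step 13 | 7-(benzyloxy)-3-[3-(benzyloxy)-4,5-dimethoxyphenyl]-5-hydroxy-6-methoxy-4H-chromen-4-one | COc1cc(-c2coc3cc(OCc4ccccc4)c(OC)c(O)c3c2=O)cc(OCc2ccccc2)c1OC
F5 | step 13 | 7-(benzyloxy)-3-[3-(benzyloxy)-4,5-dimethoxyphenyl]-8-bromo-5-hydroxy-6-methoxy-4H-chromen-4-one | COc1cc(-c2coc3c(Br)c(OCc4ccccc4)c(OC)c(O)c3c2=O)cc(OCc2ccccc2)c1OC
F6 | step 14 | 5,7,8-tris(benzyloxy)-3-[3-(benzyloxy)-4,5-dimethoxyphenyl]-6-methoxy-4H-chromen-4-one | COc1cc(-c2coc3c(OCc4ccccc4)c(OCc4ccccc4)c(OC)c(OCc4ccccc4)c3c2=O)cc(OCc2ccccc2)c1OC
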